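## Structural features

The target (C25H24O6) is an achiral flavone. Ring A is a phloroglucinol-type benzene ring with hydroxyls at C5 and C7 and a 3-methylbut-2-enyl (prenyl) group at C8; it is fused through C4a/C8a to the γ-pyranone ring C, whose C2 carries ring B. Ring B is the benzene ring of a 2,2-dimethyl-2H-chromene: an O–C(CH3)2–CH=CH unit bridges the 4'-oxygen and C5', and C3' keeps a free phenol. There is no stereocentre, so no stereocentres stand next to each other and every selectivity question is one of regio- or chemoselectivity. The fragile parts are the prenyl double bond beside the C7 phenol (acid closes it to a chroman, electrophilic halogen to a halochroman), the styrene-like C3=C4 bond of the chromene (acid, oxidants, hydrogenation) and the very electron-rich ring A. The real difficulty is to have the prenyl group at C8 and not at C6, which means deciding which of the two ortho oxygens of ring A becomes O1, while both alkenes survive every step. The key step uses the fact that C2–C3–C4 of ring C is a 1,3-dioxygenated three-carbon link between rings A and B, and that the acyl carbon C4 sits on ring A between two oxygen-bearing ortho carbons (C5 and C8a). C4 can therefore enter as a nitrile oxide carbon shielded against dimerisation, and C3 and C2 as the two carbons of a terminal alkyne on ring B.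

## Logic of the disconnections

**19 to 16.** The O1–C2 bond of ring C is cut, the C4 carbonyl is traced back to a C4–NH2 enamine carbon, and the three O–CH2OCH3 bonds are restored. Ring C disappears and an open three-carbon chain between two aryl halves remains. The forward step demands that only the oxygen beside the prenyl group is free when the ring closes, and that the acid exposure is short enough for the prenyl and chromene alkenes.

**16 to 15.** The nitrogen on C4 is reconnected to the oxygen on C2. The open enaminone becomes a stable aromatic isoxazole that can be carried and purified. The forward step must cut only the N–O bond and must not touch the two C=C bonds, which rules out hydrogenation.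

**15 to 14.** The phenol O–H is replaced by an O–Si bond. Nothing is gained in skeleton, but the phenol beside the prenyl group is hidden while the dipole is made. The forward step must remove silicon without touching the acetals.

**14 to 6 and 12 (through 13).** The C3–C4 bond and the O–C2 bond (flavone numbering) are cut. This is the largest simplification: the molecule falls into two halves of similar size, each an aromatic aldehyde derivative. The forward step demands 3,5-regiochemistry, reaction at the alkyne and not at the chromene or prenyl alkene, and a dipole that lives long enough.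

**6 to 5 to 4 to 3 to 1 and 2.** The C=N bond, the O–Si bond, two O–CH2 acetal bonds and the C8–CH2 bond of the prenyl group are cut in turn. The prenyl group goes on first, while the two free ring carbons of 1 are equivalent. The prenyl group then differentiates the two ortho hydroxyls by its bulk. The forward steps demand mono-C-alkylation over O- and double alkylation, and acetal formation at the para oxygen and the less hindered ortho oxygen only.

**12 to 11.** The triple bond is cut between its two carbons; the terminal carbon comes from a one-carbon reagent. The forward step needs a non-enolisable aldehyde, which 11 is.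

**11 to 10.** The C4–C4a bond of the chromene is cut and the ether oxygen is returned to a propargylic carbon. The pyran ring becomes a simple aryl propargyl ether. The forward rearrangement needs a single free ortho carbon, which the acetal on the other side guarantees.

**10 to 9 to 7 and 8.** One O–CH2 acetal bond and the O–C(CH3)2 ether bond are cut. The forward alkylation must take place at the hydroxyl para to the formyl group only.

## Other disconnections considered

**Alternative 1:** The cut runs through C4a–C4 and O1–C2, so that ring C is made from phloroglucinol A1 and the ring B β-keto ester A2. In the forward sense A1 and A2 would be melted together without solvent at about 250 °C (Mentzer fusion). Thermal C-acylation of A1 and cyclodehydration through the neighbouring hydroxyl would close ring C and give the des-prenyl flavone triol A3.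
- In its favour: A1 is threefold symmetric, so the ring closure has no regiochemical question. No protecting group is needed. Two bonds and a ring come from two simple pieces in one operation. A2 lies a few steps from aldehyde 11.
- Against it here: A3 lacks the C8 prenyl group. It would have to be introduced on a 5,7-dihydroxyflavone whose C6 and C8 are both nucleophilic and whose three phenols compete as O-nucleophiles, so the one hard question of this target is left to a poorly controlled last operation. The melt is also severe for the 2H-chromene (thermal opening to an o-quinone methide) and its free phenol, and Pechmann-type coumarin formation can compete.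
- Comparison: up to the flavone core the alternative is the better of the two in step count and in freedom from protecting groups. On structure the chosen plan is stronger, because the prenyl group goes onto symmetric 1 and then marks the oxygen that becomes O1. On mechanism, a cycloaddition at 70 °C between two finished halves is gentler than a condensation at 250 °C. Once the operations needed to steer a prenyl group to C8 of A3 are added (protection, O-prenylation at the 5-hydroxyl, para-selective Claisen–Cope shift), the step advantage should shrink to about parity.

**Alternative 2:** The cut is the C3=C4 double bond of the pyran on ring B, leading back to the diene A4, which carries a 5'-vinyl group and a 4'-O-(1,1-dimethylallyl) ether. Forward, ring-closing metathesis with the second-generation Grubbs catalyst RuCl2(PCy3)(H2IMes)(=CHPh) would close the pyran and give A5, the 7,3'-bis-MOM ether of the target.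
- In its favour: the ring closure is neutral and runs near room temperature. The chromene is made late and never meets the oxidant, Mo(CO)6 or strong base. Ring-closing metathesis of o-vinylaryl allyl ethers to 2H-chromenes is an established reaction type, and the chelated 5-hydroxyl and the pyranone should be tolerated.
- Against it here: the cut removes two carbons and leaves rings A and C and the C8 question untouched, so a complete flavone synthesis is still needed, now with two extra handles on ring B. A4 needs a tertiary allyl aryl ether on a phenol flanked by two ortho substituents, which is hard to make and prone to ionisation or sigmatropic shifts, and a vinyl group from an additional cross-coupling. The C8 prenyl group is a third alkene that the ruthenium carbene, or the small olefin released on ring closure, could truncate by cross-metathesis.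
- Comparison: the alternative is the equal or the better of the chosen plan in the mildness of its ring-forming event and in sparing the chromene from later reagents. Mechanistically both rest on reliable reaction classes. Structurally it solves a sub-problem that the chosen plan solves in one thermal step (10 to 11). In step economy it is clearly worse.

**Alternative 3:** The cut is the C7–C8 bond of ring A, leading back to the pyranone A6. A6 has a 4-methylpent-3-enyl chain on the ring carbon next to the ring oxygen and a β-keto ester on the neighbouring ring carbon. Forward, excess LiN(iPr)2 would deprotonate the CH2 attached to the pyranone. The carbanion would attack the ester carbon in a Dieckmann closure, and enolisation would give the aromatic ring A of A7, the 3'-O-MOM ether of the target.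
- In its favour: the prenyl position is fixed by the carbon chain, so the C6/C8 question does not arise. Ring A appears with both phenols free, so it needs no protecting groups. The logic resembles a polyketide folding.
- Against it here: A6 is a fully substituted pyranone with three different carbon substituents, and its preparation should take more steps than both fragments of the chosen route together. Under excess amide base the β-keto ester is deprotonated first, and its enolate is conjugated with the ester carbonyl that must act as the electrophile. Further acidic sites (the allylic CH2 of the side chain, C3–H) and aldol-type closures could compete.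
- Comparison: on regiochemical certainty and protecting-group economy the alternative is the equal or the better of the chosen plan. On mechanism it is less secure (polyanion chemistry on a deactivated ester). In total step economy it is worse.

Key step: step 9

Remark on the chemistry: the atom mapping of dipole, alkyne and isoxazole onto the target (nitrile oxide carbon = C4, terminal alkyne carbon = C3, internal alkyne carbon = C2, phenol oxygen beside the prenyl group = O1) is consistent and needs no correction; the one design change is that the phenol beside the prenyl group is carried through the dipole generation as a tert-butyldimethylsilyl ether and the aldoxime is dehydrogenated with PhI(OAc)2 instead of an N-chloro imide, because a free o-prenylphenol on a trioxygenated ring would be open to chloro-etherification, ring chlorination and addition to the dipole; the bonds formed, the ring closed and the skeletons are unchanged, and the free-phenol isoxazole appears as 15.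

## Route

**Step 1**
Reactants: 1 2,4,6-trihydroxybenzaldehyde; 2 prenyl bromide (1-bromo-3-methylbut-2-ene)
Product: 3 2,4,6-trihydroxy-3-(3-methylbut-2-en-1-yl)benzaldehyde
Conditions: 2 (1.0 equiv), 10% aq. KOH, 0 °C to rt
Reagents that add atoms: none
Why: C-alkylation of the phloroglucinol phenoxide (ambident anion; in water the oxygens are solvated and the ring carbon reacts); C3 and C5 of 1 are equivalent, so only one mono-C-prenyl product is possible, and one equivalent of 2 at low temperature limits O-alkylation and double alkylation.

**Step 2**
Reactants: 3 2,4,6-trihydroxy-3-(3-methylbut-2-en-1-yl)benzaldehyde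
Product: 4 2-hydroxy-4,6-bis(methoxymethoxy)-3-(3-methylbut-2-en-1-yl)benzaldehyde
Conditions: MOMCl (2.1 equiv), i-Pr2NEt, CH2Cl2, 0 °C
Reagents that add atoms: chloromethyl methyl ether (MOMCl), COCCl
Why: Phenol O-alkylation with a chloromethyl ether; the para hydroxyl (most acidic) and the ortho hydroxyl not flanked by the prenyl group should react, while the hydroxyl between the formyl and prenyl groups stays as the hydrogen-bonded chelate, and this is the oxygen that must later become O1.

**Step 3**
Reactants: 4 2-hydroxy-4,6-bis(methoxymethoxy)-3-(3-methylbut-2-en-1-yl)benzaldehyde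
Product: 5 2-(tert-butyldimethylsilyloxy)-4,6-bis(methoxymethoxy)-3-(3-methylbut-2-en-1-yl)benzaldehyde
Conditions: TBSCl, imidazole, DMF, 40 °C
Reagents that add atoms: tert-butyldimethylsilyl chloride (TBSCl), CC(C)(C)[Si](C)(C)Cl
Why: Silylation of the chelated phenol under imidazole/DMF conditions; the cap removes the free o-prenylphenol before any oxidant is used and is orthogonal to the MOM acetals.

**Step 4**
Reactants: 5 2-(tert-butyldimethylsilyloxy)-4,6-bis(methoxymethoxy)-3-(3-methylbut-2-en-1-yl)benzaldehyde
Product: 6 (E)-2-(tert-butyldimethylsilyloxy)-4,6-bis(methoxymethoxy)-3-(3-methylbut-2-en-1-yl)benzaldehyde oxime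
Conditions: NH2OH·HCl, NaOAc, EtOH–H2O, rt
Reagents that add atoms: hydroxylamine hydrochloride, Cl.NO
Why: Condensation of the aldehyde with hydroxylamine in acetate buffer should give the (E)-aldoxime; at about pH 5 the aryl silyl ether and the acetals are stable, and the oxime geometry is of no consequence later.

**Step 5**
Reactants: 7 3,4-dihydroxybenzaldehyde; 8 3-chloro-3-methylbut-1-yne
Product: 9 3-hydroxy-4-[(2-methylbut-3-yn-2-yl)oxy]benzaldehyde
Conditions: K2CO3 (1.1 equiv), KI, CuI (cat.), DMF, 60 °C, N2
Reagents that add atoms: none
Why: Copper-assisted O-alkylation of a phenoxide with a tertiary propargylic chloride; with one equivalent of K2CO3 only the 4-hydroxyl, para to the formyl group and the more acidic, is ionised and alkylated.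

**Step 6**
Reactants: 9 3-hydroxy-4-[(2-methylbut-3-yn-2-yl)oxy]benzaldehyde
Product: 10 3-(methoxymethoxy)-4-[(2-methylbut-3-yn-2-yl)oxy]benzaldehyde
Conditions: MOMCl, i-Pr2NEt, CH2Cl2, 0 °C to rt
Reagents that add atoms: chloromethyl methyl ether (MOMCl), COCCl
Why: Standard MOM protection of the remaining, non-chelated phenol; it blocks one ortho position for the rearrangement and protects the catechol-type oxygen through the later base and oxidant steps.

**Step 7**
Reactants: 10 3-(methoxymethoxy)-4-[(2-methylbut-3-yn-2-yl)oxy]benzaldehyde
Product: 11 8-(methoxymethoxy)-2,2-dimethyl-2H-chromene-6-carbaldehyde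
Conditions: PhNEt2, 190 °C
Reagents that add atoms: none
Why: Aromatic propargyl Claisen rearrangement to the only free ortho carbon, tautomerisation, 1,5-hydrogen shift of the o-allenylphenol and oxa-6π electrocyclisation should give the 2,2-dimethyl-2H-chromene as a single regioisomer; the basic medium protects the acetal.

**Step 8**
Reactants: 11 8-(methoxymethoxy)-2,2-dimethyl-2H-chromene-6-carbaldehyde
Product: 12 6-ethynyl-8-(methoxymethoxy)-2,2-dimethyl-2H-chromene
Conditions: dimethyl (1-diazo-2-oxopropyl)phosphonate, K2CO3, MeOH, rt
Reagents that add atoms: dimethyl (1-diazo-2-oxopropyl)phosphonate (Ohira–Bestmann reagent), COP(=O)(OC)C(=[N+]=[N-])C(C)=O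
Why: Ohira–Bestmann homologation: the diazophosphonate anion released by methanolysis adds to the non-enolisable aryl aldehyde and the diazoalkene loses N2 with a 1,2-shift to give the terminal alkyne; K2CO3 in MeOH leaves the acetal and the chromene untouched.

**Step 9**
Reactants: 6 (E)-2-(tert-butyldimethylsilyloxy)-4,6-bis(methoxymethoxy)-3-(3-methylbut-2-en-1-yl)benzaldehyde oxime; 12 6-ethynyl-8-(methoxymethoxy)-2,2-dimethyl-2H-chromene
Product: 14 3-[2-(tert-butyldimethylsilyloxy)-4,6-bis(methoxymethoxy)-3-(3-methylbut-2-en-1-yl)phenyl]-5-[8-(methoxymethoxy)-2,2-dimethyl-2H-chromen-6-yl]isoxazole, via silyl-capped nitrile oxide 13 (not isolated)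
Conditions: PhI(OAc)2 (1.1 equiv), MeOH, 0 °C; aq. NaHCO3 wash; then 12 (1.3 equiv), PhMe, 70 °C
Reagents that add atoms: none
Why: PhI(OAc)2 dehydrogenates the aldoxime of 6 (ligand exchange at iodine, then loss of PhI and AcOH) to the nitrile oxide 13, which should persist because both ortho positions carry oxygen substituents that block the approach needed for furoxan formation, so the oxidant can be consumed and washed out before 12 is added. 13 and the terminal alkyne then combine in a concerted, asynchronous 1,3-dipolar (Huisgen) cycloaddition; the closest known reaction type is the nitrile oxide–arylacetylene route to 3,5-diarylisoxazoles. The five-membered isoxazole is closed intermolecularly in one (3+2) event that forms the C3–C4 bond and the O–C2 bond (flavone numbering) together. No stereocentre is formed. The step needs 3,5-regioselectivity, and the terminal alkyne secures it: its unsubstituted carbon bonds to the nitrile oxide carbon, which is both the sterically easier approach to the di-ortho-substituted aryl group and the orbital-favoured one. It also needs chemoselectivity for the alkyne: the prenyl alkene is trisubstituted and the chromene alkene is cis-disubstituted next to a quaternary carbon, so both should be far slower dipolarophiles. The silyl cap keeps the phenol from adding to the dipole, and the halogen-free oxidant spares both alkenes and the electron-rich ring.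

**Step 10**
Reactants: 14 3-[2-(tert-butyldimethylsilyloxy)-4,6-bis(methoxymethoxy)-3-(3-methylbut-2-en-1-yl)phenyl]-5-[8-(methoxymethoxy)-2,2-dimethyl-2H-chromen-6-yl]isoxazole
Product: 15 3,5-bis(methoxymethoxy)-2-{5-[8-(methoxymethoxy)-2,2-dimethyl-2H-chromen-6-yl]isoxazol-3-yl}-6-(3-methylbut-2-en-1-yl)phenol
Conditions: TBAF, AcOH, THF, 0 °C
Reagents that add atoms: none
Why: Fluoride cleaves the aryl silyl ether (strong Si–F bond, phenoxide leaving group) while acetic acid buffers the phenoxide; MOM acetals, isoxazole and both alkenes are inert.

**Step 11**
Reactants: 15 3,5-bis(methoxymethoxy)-2-{5-[8-(methoxymethoxy)-2,2-dimethyl-2H-chromen-6-yl]isoxazol-3-yl}-6-(3-methylbut-2-en-1-yl)phenol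
Product: 16 (Z)-3-amino-3-[2-hydroxy-4,6-bis(methoxymethoxy)-3-(3-methylbut-2-en-1-yl)phenyl]-1-[8-(methoxymethoxy)-2,2-dimethyl-2H-chromen-6-yl]prop-2-en-1-one
Conditions: Mo(CO)6, MeCN–H2O, 80 °C
Reagents that add atoms: none
Why: Reductive cleavage of the isoxazole N–O bond by Mo(CO)6 and water, a known reaction of isoxazoles, should give the hydrogen-bonded (Z)-β-enaminoketone; unlike catalytic hydrogenation it leaves the prenyl and chromene double bonds alone.

**Step 12**
Reactants: 16 (Z)-3-amino-3-[2-hydroxy-4,6-bis(methoxymethoxy)-3-(3-methylbut-2-en-1-yl)phenyl]-1-[8-(methoxymethoxy)-2,2-dimethyl-2H-chromen-6-yl]prop-2-en-1-one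
Product: 19 5,7-dihydroxy-2-(8-hydroxy-2,2-dimethyl-2H-chromen-6-yl)-8-(3-methylbut-2-en-1-yl)-4H-chromen-4-one, via tris-MOM 4-iminoflavone 17 (not isolated), via tris-MOM flavone 18 (not isolated)
Conditions: 1 M HCl (aq), THF, rt; then 3 M HCl (aq), MeOH, 55 °C
Reagents that add atoms: water, O
Why: In dilute acid the only free phenol adds to the protonated enaminone carbonyl (6-exo-trig) and water is lost to give 17 as its 4-aminobenzopyrylium salt before any acetal is cleaved, which fixes the prenyl group at C8; the stronger acid in aqueous methanol then hydrolyses the C4 iminium to the flavone 18 and removes the three MOM groups by acetal solvolysis.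

## Compound list

1 | 2,4,6-trihydroxybenzaldehyde | O=Cc1c(O)cc(O)cc1O | starting material
2 | prenyl bromide (1-bromo-3-methylbut-2-ene) | CC(C)=CCBr | starting material
3 | 2,4,6-trihydroxy-3-(3-methylbut-2-en-1-yl)benzaldehyde | O=Cc1c(O)cc(O)c(CC=C(C)C)c1O | intermediate
4 | 2-hydroxy-4,6-bis(methoxymethoxy)-3-(3-methylbut-2-en-1-yl)benzaldehyde | O=Cc1c(O)c(CC=C(C)C)c(OCOC)cc1OCOC | intermediate
5 | 2-(tert-butyldimethylsilyloxy)-4,6-bis(methoxymethoxy)-3-(3-methylbut-2-en-1-yl)benzaldehyde | O=Cc1c(O[Si](C)(C)C(C)(C)C)c(CC=C(C)C)c(OCOC)cc1OCOC | intermediate
6 | (E)-2-(tert-butyldimethylsilyloxy)-4,6-bis(methoxymethoxy)-3-(3-methylbut-2-en-1-yl)benzaldehyde oxime | O/N=C/c1c(O[Si](C)(C)C(C)(C)C)c(CC=C(C)C)c(OCOC)cc1OCOC | intermediate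
7 | 3,4-dihydroxybenzaldehyde | O=Cc1ccc(O)c(O)c1 | starting material
8 | 3-chloro-3-methylbut-1-yne | CC(C)(Cl)C#C | starting material
9 | 3-hydroxy-4-[(2-methylbut-3-yn-2-yl)oxy]benzaldehyde | O=Cc1ccc(OC(C)(C)C#C)c(O)c1 | intermediate
10 | 3-(methoxymethoxy)-4-[(2-methylbut-3-yn-2-yl)oxy]benzaldehyde | O=Cc1ccc(OC(C)(C)C#C)c(OCOC)c1 | intermediate
11 | 8-(methoxymethoxy)-2,2-dimethyl-2H-chromene-6-carbaldehyde | O=Cc1cc(OCOC)c2OC(C)(C)C=Cc2c1 | intermediate
12 | 6-ethynyl-8-(methoxymethoxy)-2,2-dimethyl-2H-chromene | C#Cc1cc(OCOC)c2OC(C)(C)C=Cc2c1 | intermediate
13 | 2-(tert-butyldimethylsilyloxy)-4,6-bis(methoxymethoxy)-3-(3-methylbut-2-en-1-yl)benzonitrile oxide | [O-][N+]#Cc1c(O[Si](C)(C)C(C)(C)C)c(CC=C(C)C)c(OCOC)cc1OCOC | intermediate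
14 | 3-[2-(tert-butyldimethylsilyloxy)-4,6-bis(methoxymethoxy)-3-(3-methylbut-2-en-1-yl)phenyl]-5-[8-(methoxymethoxy)-2,2-dimethyl-2H-chromen-6-yl]isoxazole | CC(C)=CCc1c(O[Si](C)(C)C(C)(C)C)c(-c2cc(-c3cc(OCOC)c4OC(C)(C)C=Cc4c3)on2)c(OCOC)cc1OCOC | intermediate
15 | 3,5-bis(methoxymethoxy)-2-{5-[8-(methoxymethoxy)-2,2-dimethyl-2H-chromen-6-yl]isoxazol-3-yl}-6-(3-methylbut-2-en-1-yl)phenol | CC(C)=CCc1c(O)c(-c2cc(-c3cc(OCOC)c4OC(C)(C)C=Cc4c3)on2)c(OCOC)cc1OCOC | intermediate
16 | (Z)-3-amino-3-[2-hydroxy-4,6-bis(methoxymethoxy)-3-(3-methylbut-2-en-1-yl)phenyl]-1-[8-(methoxymethoxy)-2,2-dimethyl-2H-chromen-6-yl]prop-2-en-1-one | CC(C)=CCc1c(O)c(/C(N)=C/C(=O)c2cc(OCOC)c3OC(C)(C)C=Cc3c2)c(OCOC)cc1OCOC | intermediate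
17 | 5,7-bis(methoxymethoxy)-2-[8-(methoxymethoxy)-2,2-dimethyl-2H-chromen-6-yl]-8-(3-methylbut-2-en-1-yl)-4H-chromen-4-imine | CC(C)=CCc1c(OCOC)cc(OCOC)c2c(=N)cc(-c3cc(OCOC)c4OC(C)(C)C=Cc4c3)oc12 | intermediate
18 | 5,7-bis(methoxymethoxy)-2-[8-(methoxymethoxy)-2,2-dimethyl-2H-chromen-6-yl]-8-(3-methylbut-2-en-1-yl)-4H-chromen-4-one | CC(C)=CCc1c(OCOC)cc(OCOC)c2c(=O)cc(-c3cc(OCOC)c4OC(C)(C)C=Cc4c3)oc12 | intermediate
19 | 5,7-dihydroxy-2-(8-hydroxy-2,2-dimethyl-2H-chromen-6-yl)-8-(3-methylbut-2-en-1-yl)-4H-chromen-4-one | CC(C)=CCc1c(O)cc(O)c2c(=O)cc(-c3cc(O)c4c(c3)C=CC(C)(C)O4)oc12 | target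

## Step count and least certain steps

Total step count: 12. Longest linear sequence: 8 steps (steps 1–4 and 9–12 from 1; equally steps 5–8 and 9–12 from 7).

**Step 9 (key step).** The most likely failure is a slow union of the hindered dipole with the alkyne. The dipole could then decay (isomerisation to the isocyanate, addition of residual acetic acid) or add to the chromene C3=C4 bond. The fallback gives up the cycloaddition and joins the same halves by carbonyl addition. It sets out from 5 and 12 and comes back to the route at 18. Alkyne 12 would be deprotonated with n-BuLi (THF, −78 °C) and added to aldehyde 5 to give the racemic propargylic alcohol F1. Oxidation with MnO2 in CH2Cl2 should give the ynone F2. TBAF/AcOH should free the phenol ynone F3. Et2NH in EtOH would then add to the ynone, and the phenol would displace the amine in the 6-endo sense (this avoids aurone formation) to give 18. 18 is deprotected under the second-stage conditions of step 12.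

**Step 1.** The most likely failure is alkylation at oxygen or twice at carbon, leaving little mono-C-prenyl product. The fallback sets out from 1 and comes back at 4. It places the acetals first and then the prenyl group by a sigmatropic shift, and it also removes the reliance of step 2 on steric differentiation of the two ortho hydroxyls. MOMCl/i-Pr2NEt should give 2-hydroxy-4,6-bis(methoxymethoxy)benzaldehyde F4. Alkylation of the remaining phenol with 8 (K2CO3, KI, CuI, DMF) should give the propargyl ether F5. Semi-hydrogenation (H2, Pd/CaCO3 poisoned with Pb(OAc)2, quinoline) should give the 1,1-dimethylallyl ether F6. Aromatic Claisen rearrangement in PhMe at 110 °C should deliver the prenyl group to the only free ortho carbon and give 4.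

**Step 5.** The most likely failure is alkylation of both phenols, or elimination of the tertiary chloride outrunning substitution at the poorly nucleophilic phenoxide. The fallback sets out from 7 and comes back at 10. It differentiates the two hydroxyls with a temporary allyl group. Allyl bromide with one equivalent of K2CO3 should give 4-(allyloxy)-3-hydroxybenzaldehyde F7. MOMCl/i-Pr2NEt should give 4-(allyloxy)-3-(methoxymethoxy)benzaldehyde F8. Pd(PPh3)4 with morpholine should give 4-hydroxy-3-(methoxymethoxy)benzaldehyde F9. F9 has a single phenol, which is alkylated with 8 to give 10.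

**Step 12.** The most likely failure is acid-promoted addition of the C7 hydroxyl to the prenyl double bond (chroman formation), made worse if hydrolysis of the C4 iminium is slow and the acid exposure has to be prolonged. The fallback separates ring closure from deprotection and replaces protic solvolysis by a soft-nucleophile cleavage. It sets out from 16 and comes back at 19. Ring closure and hydrolysis would be run in buffered aqueous AcOH/NaOAc at 60 °C and 18 isolated. The acetals would then be cleaved with ZnBr2 and n-PrSH in CH2Cl2 at 0 °C. This fallback makes no compound outside the compound list.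

## Further compounds

F1 | step 9 | rac-1-[2-(tert-butyldimethylsilyloxy)-4,6-bis(methoxymethoxy)-3-(3-methylbut-2-en-1-yl)phenyl]-3-[8-(methoxymethoxy)-2,2-dimethyl-2H-chromen-6-yl]prop-2-yn-1-ol | CC(C)=CCc1c(O[Si](C)(C)C(C)(C)C)c(C(O)C#Cc2cc(OCOC)c3OC(C)(C)C=Cc3c2)c(OCOC)cc1OCOC
F2 | step 9 | 1-[2-(tert-butyldimethylsilyloxy)-4,6-bis(methoxymethoxy)-3-(3-methylbut-2-en-1-yl)phenyl]-3-[8-(methoxymethoxy)-2,2-dimethyl-2H-chromen-6-yl]prop-2-yn-1-one | CC(C)=CCc1c(O[Si](C)(C)C(C)(C)C)c(C(=O)C#Cc2cc(OCOC)c3OC(C)(C)C=Cc3c2)c(OCOC)cc1OCOC
F3 | step 9 | 1-[2-hydroxy-4,6-bis(methoxymethoxy)-3-(3-methylbut-2-en-1-yl)phenyl]-3-[8-(methoxymethoxy)-2,2-dimethyl-2H-chromen-6-yl]prop-2-yn-1-one | CC(C)=CCc1c(O)c(C(=O)C#Cc2cc(OCOC)c3OC(C)(C)C=Cc3c2)c(OCOC)cc1OCOC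
F4 | step 1 | 2-hydroxy-4,6-bis(methoxymethoxy)benzaldehyde | O=Cc1c(O)cc(OCOC)cc1OCOC
F5 | step 1 | 4,6-bis(methoxymethoxy)-2-[(2-methylbut-3-yn-2-yl)oxy]benzaldehyde | O=Cc1c(OC(C)(C)C#C)cc(OCOC)cc1OCOC
F6 | step 1 | 4,6-bis(methoxymethoxy)-2-[(2-methylbut-3-en-2-yl)oxy]benzaldehyde | O=Cc1c(OC(C)(C)C=C)cc(OCOC)cc1OCOC
F7 | step 5 | 4-(allyloxy)-3-hydroxybenzaldehyde | O=Cc1ccc(OCC=C)c(O)c1
F8 | step 5 | 4-(allyloxy)-3-(methoxymethoxy)benzaldehyde | O=Cc1ccc(OCC=C)c(OCOC)c1
F9 | step 5 | 4-hydroxy-3-(methoxymethoxy)benzaldehyde | O=Cc1ccc(O)c(OCOC)c1
F0 | step 12 | none | none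
A1 | alternative 1 | phloroglucinol (benzene-1,3,5-triol) | Oc1cc(O)cc(O)c1
A2 | alternative 1 | ethyl 3-(8-hydroxy-2,2-dimethyl-2H-chromen-6-yl)-3-oxopropanoate | CCOC(=O)CC(=O)c1cc(O)c2OC(C)(C)C=Cc2c1
A3 | alternative 1 | 5,7-dihydroxy-2-(8-hydroxy-2,2-dimethyl-2H-chromen-6-yl)-4H-chromen-4-one | CC1(C)C=Cc2cc(-c3cc(=O)c4c(O)cc(O)cc4o3)cc(O)c2O1
A4 | alternative 2 | 5-hydroxy-7-(methoxymethoxy)-2-{3-(methoxymethoxy)-4-[(2-methylbut-3-en-2-yl)oxy]-5-vinylphenyl}-8-(3-methylbut-2-en-1-yl)-4H-chromen-4-one | CC(C)=CCc1c(OCOC)cc(O)c2c(=O)cc(-c3cc(OCOC)c(OC(C)(C)C=C)c(C=C)c3)oc12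
A5 | alternative 2 | 5-hydroxy-7-(methoxymethoxy)-2-[8-(methoxymethoxy)-2,2-dimethyl-2H-chromen-6-yl]-8-(3-methylbut-2-en-1-yl)-4H-chromen-4-one | CC(C)=CCc1c(OCOC)cc(O)c2c(=O)cc(-c3cc(OCOC)c4OC(C)(C)C=Cc4c3)oc12
A6 | alternative 3 | methyl 3-{6-[8-(methoxymethoxy)-2,2-dimethyl-2H-chromen-6-yl]-2-(4-methylpent-3-en-1-yl)-4-oxo-4H-pyran-3-yl}-3-oxopropanoate | COC(=O)CC(=O)c1c(CCC=C(C)C)oc(-c2cc(OCOC)c3OC(C)(C)C=Cc3c2)cc1=O
A7 | alternative 3 | 5,7-dihydroxy-2-[8-(methoxymethoxy)-2,2-dimethyl-2H-chromen-6-yl]-8-(3-methylbut-2-en-1-yl)-4H-chromen-4-one | CC(C)=CCc1c(O)cc(O)c2c(=O)cc(-c3cc(OCOC)c4OC(C)(C)C=Cc4c3)oc12
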